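**Plan**

- Retrosynthetic cuts (chroman numbering O1, C2, C3, C4, C4a–C8a; side-chain carbons C1'–C6' counted from C2): first the C1'=C2' bond (Julia–Kocienski olefination of a chroman-2-carbaldehyde with a C15 allylic sulfone from dihydro-β-ionone), then C5–C6 and C7–C8 of the benzoate ring (dehydrogenation, then Diels–Alder), then the two exocyclic C=CH2 bonds of the diene back to a δ-lactone.
- Enabling feature: the carboxyl sits on C6, para to the ether oxygen O1 on C8a. A 2-alkoxy-1,3-diene C8=C8a(O1)–C4a=C5 places a propiolate ester exactly there, so the benzene ring C4a–C8a can be grown onto a preformed chiral oxane.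
- Forward order: the oxane ring arises first as a δ-lactone (epoxide opening, hydroboration, oxidative lactonisation); two methylenations give the bis-exocyclic diene; the carbocycle closes in the cycloaddition and is dehydrogenated; the side chain is joined last and the ester hydrolysed.
- Stereochemistry: C2 (R in the target) comes unchanged from (S)-2-methylglycidol, whose quaternary C–O bond is never broken. 3'E is fixed in the Horner–Wadsworth–Emmons step (isomer separation), 1'E in the Julia–Kocienski step.
- The C2 substituent rides through the key step as CH2OTBDPS, so the tertiary dienylic C–O bond and the triene never meet Lewis-acidic Ti/Al residues or DDQ.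

Key step: step 8

Remark: metal salts of a reactant or product (enolates, alkoxides, carboxylates, metallated sulfone) and fleeting adducts inside one mechanistic cascade are not numbered; covalent intermediates that persist between two operations of a step are.

**Step 1**
Reactants: 1 (S)-2-methylglycidol
Product: 2 tert-butyl{[(2R)-2-methyloxiran-2-yl]methoxy}diphenylsilane
Conditions: TBDPSCl, imidazole, CH2Cl2, 0 °C → rt
Reagents that add atoms: tert-butyl(chloro)diphenylsilane, CC(C)(C)[Si](Cl)(c1ccccc1)c1ccccc1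
Why: Imidazole-mediated silyl ether formation at the primary hydroxyl leaves the epoxide and the quaternary centre untouched; the descriptor changes from S to R only because the silyloxymethyl arm now outranks the epoxide CH2.

**Step 2**
Reactants: 2 tert-butyl{[(2R)-2-methyloxiran-2-yl]methoxy}diphenylsilane
Product: 3 (2R)-1-[(tert-butyldiphenylsilyl)oxy]-2-methylhex-5-en-2-ol
Conditions: allylMgBr, CuI (10 mol %), THF, −30 → 0 °C; aq NH4Cl
Reagents that add atoms: allylmagnesium bromide, C=CC[Mg]Br
Why: Copper-catalysed Grignard opening of the 2,2-disubstituted epoxide should proceed by SN2 attack at the unsubstituted CH2 terminus, so the C–O bond at the quaternary carbon and its configuration are retained.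

**Step 3**
Reactants: 3 (2R)-1-[(tert-butyldiphenylsilyl)oxy]-2-methylhex-5-en-2-ol
Product: 5 (5R)-6-[(tert-butyldiphenylsilyl)oxy]-5-methylhexane-1,5-diol, via B-alkyl-9-BBN adduct 4 (not isolated)
Conditions: 9-BBN (2.2 equiv), THF, 0 °C → rt; then 3 M NaOH, 30% H2O2, 0 °C → rt
Reagents that add atoms: 9-borabicyclo[3.3.1]nonane, B1C2CCCC1CCC2 (boron carried only in 4); hydrogen peroxide, OO
Why: Anti-Markovnikov hydroboration–oxidation of the monosubstituted alkene with the bulky borane should give the terminal alcohol only, and the silyl ether tolerates the brief alkaline peroxide work-up.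

**Step 4**
Reactants: 5 (5R)-6-[(tert-butyldiphenylsilyl)oxy]-5-methylhexane-1,5-diol
Product: 8 (6R)-6-{[(tert-butyldiphenylsilyl)oxy]methyl}-6-methyloxan-2-one, via hydroxy aldehyde 6 (not isolated), via lactol 7 (not isolated)
Conditions: TEMPO (0.2 equiv), PhI(OAc)2 (2.5 equiv), CH2Cl2, rt
Reagents that add atoms: none
Why: TEMPO/PhI(OAc)2 oxidative lactonisation oxidises only the primary alcohol, the aldehyde is trapped by the non-oxidisable tertiary hydroxyl as the six-membered lactol, and this is oxidised on to the δ-lactone.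

**Step 5**
Reactants: 8 (6R)-6-{[(tert-butyldiphenylsilyl)oxy]methyl}-6-methyloxan-2-one
Product: 9 (6R)-6-{[(tert-butyldiphenylsilyl)oxy]methyl}-3-[(dimethylamino)methyl]-6-methyloxan-2-one (C3 epimers)
Conditions: LDA, THF, −78 °C; then CH2=NMe2+ I−, −78 °C → rt
Reagents that add atoms: Eschenmoser's salt (N,N-dimethylmethyleneiminium iodide), C=[N+](C)C.[I-]
Why: Mannich reaction of the lactone lithium enolate with the preformed iminium salt installs the one-carbon unit at C3; the C3 configuration is irrelevant because that centre becomes sp2 in the next step.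

**Step 6**
Reactants: 9 (6R)-6-{[(tert-butyldiphenylsilyl)oxy]methyl}-3-[(dimethylamino)methyl]-6-methyloxan-2-one
Product: 11 (6R)-6-{[(tert-butyldiphenylsilyl)oxy]methyl}-6-methyl-3-methylideneoxan-2-one, via trimethylammonium iodide 10 (not isolated)
Conditions: MeI, THF, rt; then sat. aq NaHCO3, CH2Cl2, rt
Reagents that add atoms: iodomethane, CI (methyl carried only in 10)
Why: Exhaustive N-methylation followed by E1cB (Hofmann-type) loss of trimethylamine under bicarbonate should give the exocyclic α-methylene lactone, the mild base avoiding migration of the double bond into the ring.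

**Step 7**
Reactants: 11 (6R)-6-{[(tert-butyldiphenylsilyl)oxy]methyl}-6-methyl-3-methylideneoxan-2-one
Product: 12 tert-butyl{[(2R)-2-methyl-5,6-dimethylideneoxan-2-yl]methoxy}diphenylsilane
Conditions: Tebbe reagent (1.3 equiv, toluene), pyridine, THF, −40 → 0 °C; 15% aq NaOH quench; filtration through basic alumina (pentane); pyridine removed by cold co-evaporation; crude used at once
Reagents that add atoms: Tebbe reagent, written as Cp2Ti=CH2·ClAlMe2, C=[Ti](C1C=CC=C1)C1C=CC=C1.C[Al](C)Cl
Why: Tebbe carbonyl methylenation ([2+2] of the titanium methylidene with the lactone C=O, then cycloreversion) is established for lactones and for α,β-unsaturated esters, where it gives 2-alkoxy-1,3-dienes; pyridine buffers the aluminium Lewis acid and the silyl ether is inert.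

**Step 8**
Reactants: 12 tert-butyl{[(2R)-2-methyl-5,6-dimethylideneoxan-2-yl]methoxy}diphenylsilane; 13 methyl propiolate
Product: 14 methyl (2R)-2-{[(tert-butyldiphenylsilyl)oxy]methyl}-2-methyl-3,4,5,8-tetrahydro-2H-chromene-6-carboxylate
Conditions: 13 (4 equiv), toluene, BHT (cat.), solid K2CO3, 70 °C, sealed tube, base-washed glassware; crude carried on
Reagents that add atoms: none
Why: A concerted, asynchronous normal-electron-demand [4+2] cycloaddition should take place between the HOMO of the oxygen-activated diene, held s-cis by the oxane ring, and the LUMO of the propiolate. The closest known reaction type is the Diels–Alder reaction of 2-alkoxy- and 2-silyloxy-1,3-dienes, including those made by titanium methylenation of unsaturated esters, with propiolates. The six-membered carbocycle C4a–C5–C6–C7–C8–C8a closes by suprafacial intermolecular annulation onto the oxane, the C5–C6 and C7–C8 bonds forming in the same event. No stereocentre is created, and C2 is remote and untouched. The step needs regioselectivity: the largest HOMO coefficient lies on the enol-ether methylene (future C8), which bonds to the propiolate β-carbon (future C7), so the ester lands on C6 para to O1, the ring oxygen overriding the weaker opposing bias of the alkyl group on C4a. Chemoselectivity is secured because 12 holds no other diene, and the amine-free, acid-free medium protects both enol ethers and the propiolate.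

**Step 9**
Reactants: 14 methyl (2R)-2-{[(tert-butyldiphenylsilyl)oxy]methyl}-2-methyl-3,4,5,8-tetrahydro-2H-chromene-6-carboxylate
Product: 15 methyl (2R)-2-{[(tert-butyldiphenylsilyl)oxy]methyl}-2-methyl-3,4-dihydro-2H-chromene-6-carboxylate
Conditions: DDQ (1.1 equiv), toluene, 0 °C → rt; filtration through basic alumina
Reagents that add atoms: none
Why: DDQ dehydrogenation of the 1,4-cyclohexadiene starts with hydride abstraction from a doubly allylic CH2 (C5 or C8) to an oxygen-stabilised arenium ion that loses a proton to the benzoate, and silyl ether and ester are inert to it.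

**Step 10**
Reactants: 15 methyl (2R)-2-{[(tert-butyldiphenylsilyl)oxy]methyl}-2-methyl-3,4-dihydro-2H-chromene-6-carboxylate
Product: 16 methyl (2R)-2-(hydroxymethyl)-2-methyl-3,4-dihydro-2H-chromene-6-carboxylate
Conditions: TBAF (1.5 equiv), AcOH (1.5 equiv), THF, rt → 40 °C
Reagents that add atoms: none
Why: Fluoride-induced desilylation frees the primary alcohol, and buffering with acetic acid keeps the methyl benzoate intact.

**Step 11**
Reactants: 16 methyl (2R)-2-(hydroxymethyl)-2-methyl-3,4-dihydro-2H-chromene-6-carboxylate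
Product: 17 methyl (2R)-2-formyl-2-methyl-3,4-dihydro-2H-chromene-6-carboxylate
Conditions: Dess–Martin periodinane (1.3 equiv), CH2Cl2, 0 °C → rt
Reagents that add atoms: none
Why: Dess–Martin oxidation converts the hindered primary alcohol into an aldehyde that has no α-hydrogen, so C2 cannot epimerise and the aldehyde cannot enolise.

**Step 12**
Reactants: 18 dihydro-β-ionone
Product: 19 ethyl (2E)-3-methyl-5-(2,6,6-trimethylcyclohex-1-en-1-yl)pent-2-enoate
Conditions: (EtO)2P(O)CH2CO2Et, NaH, THF, 0 °C → 60 °C; chromatographic removal of the minor 2Z isomer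
Reagents that add atoms: triethyl phosphonoacetate, CCOC(=O)CP(=O)(OCC)OCC
Why: Horner–Wadsworth–Emmons olefination of the methyl ketone should favour the E-trisubstituted enoate, and the Z isomer is separable at this stage.

**Step 13**
Reactants: 19 ethyl (2E)-3-methyl-5-(2,6,6-trimethylcyclohex-1-en-1-yl)pent-2-enoate
Product: 20 (2E)-3-methyl-5-(2,6,6-trimethylcyclohex-1-en-1-yl)pent-2-en-1-ol
Conditions: DIBAL-H (2.3 equiv), CH2Cl2, −78 °C; Rochelle salt
Reagents that add atoms: none
Why: DIBAL-H 1,2-reduction of the conjugated ester gives the allylic alcohol without touching the alkene geometry.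

**Step 14**
Reactants: 20 (2E)-3-methyl-5-(2,6,6-trimethylcyclohex-1-en-1-yl)pent-2-en-1-ol
Product: 21 5-{[(2E)-3-methyl-5-(2,6,6-trimethylcyclohex-1-en-1-yl)pent-2-en-1-yl]sulfanyl}-1-phenyl-1H-tetrazole
Conditions: 1-phenyl-1H-tetrazole-5-thiol, PPh3, DIAD, THF, 0 °C → rt
Reagents that add atoms: 1-phenyl-1H-tetrazole-5-thiol, Sc1nnnn1-c1ccccc1
Why: Mitsunobu thioetherification with the acidic heteroaryl thiol is a direct SN2 displacement at the primary allylic carbon and should occur without allylic transposition.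

**Step 15**
Reactants: 21 5-{[(2E)-3-methyl-5-(2,6,6-trimethylcyclohex-1-en-1-yl)pent-2-en-1-yl]sulfanyl}-1-phenyl-1H-tetrazole
Product: 22 5-{[(2E)-3-methyl-5-(2,6,6-trimethylcyclohex-1-en-1-yl)pent-2-en-1-yl]sulfonyl}-1-phenyl-1H-tetrazole
Conditions: (NH4)6Mo7O24·4H2O (10 mol %), 30% H2O2, EtOH, 0 °C → rt
Reagents that add atoms: hydrogen peroxide, OO
Why: Molybdate-catalysed peroxide oxidation of sulfide to sulfone is selective for sulfur over tri- and tetrasubstituted alkenes at low temperature, as in the preparation of prenyl-type tetrazolyl sulfones.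

**Step 16**
Reactants: 22 5-{[(2E)-3-methyl-5-(2,6,6-trimethylcyclohex-1-en-1-yl)pent-2-en-1-yl]sulfonyl}-1-phenyl-1H-tetrazole; 17 methyl (2R)-2-formyl-2-methyl-3,4-dihydro-2H-chromene-6-carboxylate
Product: 23 methyl (2R)-2-methyl-2-[(1E,3E)-4-methyl-6-(2,6,6-trimethylcyclohex-1-en-1-yl)hexa-1,3-dien-1-yl]-3,4-dihydro-2H-chromene-6-carboxylate
Conditions: 22, KHMDS, DME, −60 °C, 30 min; then 17, −60 °C → rt; aq NH4Cl
Reagents that add atoms: none
Why: In the Julia–Kocienski olefination the metallated allylic sulfone adds to the non-enolisable aldehyde, and Smiles rearrangement with loss of SO2 and tetrazolone forms C1'=C2', expected mainly E with the α-quaternary aldehyde and potassium in DME, while the 3'E geometry comes from 22 and the benzoate ester is too slow an electrophile to interfere at low temperature.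

**Step 17**
Reactants: 23 methyl (2R)-2-methyl-2-[(1E,3E)-4-methyl-6-(2,6,6-trimethylcyclohex-1-en-1-yl)hexa-1,3-dien-1-yl]-3,4-dihydro-2H-chromene-6-carboxylate
Product: 24 (2R)-2-methyl-2-[(1E,3E)-4-methyl-6-(2,6,6-trimethylcyclohex-1-en-1-yl)hexa-1,3-dien-1-yl]-3,4-dihydro-2H-chromene-6-carboxylic acid
Conditions: LiOH·H2O (5 equiv), THF/MeOH/H2O 3:1:1, rt → 40 °C; then cold 0.5 M HCl to pH 4–5
Reagents that add atoms: lithium hydroxide, [Li+].[OH-]
Why: Saponification (acyl-oxygen cleavage) of the methyl benzoate leaves the alkenes and C2 untouched, and the brief, mildly acidic work-up protects the tertiary dienylic aryl ether.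

**Compound list**

1 | (S)-2-methylglycidol | OC[C@@]1(C)CO1 | starting material
2 | tert-butyl{[(2R)-2-methyloxiran-2-yl]methoxy}diphenylsilane | CC(C)(C)[Si](c1ccccc1)(c1ccccc1)OC[C@@]1(C)CO1 | intermediate
3 | (2R)-1-[(tert-butyldiphenylsilyl)oxy]-2-methylhex-5-en-2-ol | CC(C)(C)[Si](c1ccccc1)(c1ccccc1)OC[C@@](O)(C)CCC=C | intermediate
4 | (2R)-6-(9-borabicyclo[3.3.1]nonan-9-yl)-1-[(tert-butyldiphenylsilyl)oxy]-2-methylhexan-2-ol | CC(C)(C)[Si](c1ccccc1)(c1ccccc1)OC[C@@](O)(C)CCCCB1C2CCCC1CCC2 | intermediate (not isolated)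
5 | (5R)-6-[(tert-butyldiphenylsilyl)oxy]-5-methylhexane-1,5-diol | CC(C)(C)[Si](c1ccccc1)(c1ccccc1)OC[C@@](O)(C)CCCCO | intermediate
6 | (5R)-6-[(tert-butyldiphenylsilyl)oxy]-5-hydroxy-5-methylhexanal | CC(C)(C)[Si](c1ccccc1)(c1ccccc1)OC[C@@](O)(C)CCCC=O | intermediate (not isolated)
7 | (6R)-6-{[(tert-butyldiphenylsilyl)oxy]methyl}-6-methyloxan-2-ol (both anomers) | CC(C)(C)[Si](c1ccccc1)(c1ccccc1)OC[C@@]1(C)CCCC(O)O1 | intermediate (not isolated)
8 | (6R)-6-{[(tert-butyldiphenylsilyl)oxy]methyl}-6-methyloxan-2-one | CC(C)(C)[Si](c1ccccc1)(c1ccccc1)OC[C@@]1(C)CCCC(=O)O1 | intermediate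
9 | (6R)-6-{[(tert-butyldiphenylsilyl)oxy]methyl}-3-[(dimethylamino)methyl]-6-methyloxan-2-one (C3 epimers) | CC(C)(C)[Si](c1ccccc1)(c1ccccc1)OC[C@@]1(C)CCC(CN(C)C)C(=O)O1 | intermediate
10 | {[(6R)-6-{[(tert-butyldiphenylsilyl)oxy]methyl}-6-methyl-2-oxooxan-3-yl]methyl}trimethylazanium iodide | CC(C)(C)[Si](c1ccccc1)(c1ccccc1)OC[C@@]1(C)CCC(C[N+](C)(C)C)C(=O)O1.[I-] | intermediate (not isolated)
11 | (6R)-6-{[(tert-butyldiphenylsilyl)oxy]methyl}-6-methyl-3-methylideneoxan-2-one | CC(C)(C)[Si](c1ccccc1)(c1ccccc1)OC[C@@]1(C)CCC(=C)C(=O)O1 | intermediate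
12 | tert-butyl{[(2R)-2-methyl-5,6-dimethylideneoxan-2-yl]methoxy}diphenylsilane | CC(C)(C)[Si](c1ccccc1)(c1ccccc1)OC[C@@]1(C)CCC(=C)C(=C)O1 | intermediate
13 | methyl propiolate (methyl prop-2-ynoate) | C#CC(=O)OC | starting material
14 | methyl (2R)-2-{[(tert-butyldiphenylsilyl)oxy]methyl}-2-methyl-3,4,5,8-tetrahydro-2H-chromene-6-carboxylate | CC(C)(C)[Si](c1ccccc1)(c1ccccc1)OC[C@@]1(C)CCC2=C(CC=C(C(=O)OC)C2)O1 | intermediate
15 | methyl (2R)-2-{[(tert-butyldiphenylsilyl)oxy]methyl}-2-methyl-3,4-dihydro-2H-chromene-6-carboxylate | CC(C)(C)[Si](c1ccccc1)(c1ccccc1)OC[C@@]1(C)CCc2cc(C(=O)OC)ccc2O1 | intermediate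
16 | methyl (2R)-2-(hydroxymethyl)-2-methyl-3,4-dihydro-2H-chromene-6-carboxylate | OC[C@@]1(C)CCc2cc(C(=O)OC)ccc2O1 | intermediate
17 | methyl (2R)-2-formyl-2-methyl-3,4-dihydro-2H-chromene-6-carboxylate | O=C[C@@]1(C)CCc2cc(C(=O)OC)ccc2O1 | intermediate
18 | dihydro-β-ionone, 4-(2,6,6-trimethylcyclohex-1-en-1-yl)butan-2-one | CC(=O)CCC1=C(C)CCCC1(C)C | starting material
19 | ethyl (2E)-3-methyl-5-(2,6,6-trimethylcyclohex-1-en-1-yl)pent-2-enoate | CCOC(=O)/C=C(\C)CCC1=C(C)CCCC1(C)C | intermediate
20 | (2E)-3-methyl-5-(2,6,6-trimethylcyclohex-1-en-1-yl)pent-2-en-1-ol | OC/C=C(\C)CCC1=C(C)CCCC1(C)C | intermediate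
21 | 5-{[(2E)-3-methyl-5-(2,6,6-trimethylcyclohex-1-en-1-yl)pent-2-en-1-yl]sulfanyl}-1-phenyl-1H-tetrazole | CC1=C(CC/C(C)=C/CSc2nnnn2-c2ccccc2)C(C)(C)CCC1 | intermediate
22 | 5-{[(2E)-3-methyl-5-(2,6,6-trimethylcyclohex-1-en-1-yl)pent-2-en-1-yl]sulfonyl}-1-phenyl-1H-tetrazole | CC1=C(CC/C(C)=C/CS(=O)(=O)c2nnnn2-c2ccccc2)C(C)(C)CCC1 | intermediate
23 | methyl (2R)-2-methyl-2-[(1E,3E)-4-methyl-6-(2,6,6-trimethylcyclohex-1-en-1-yl)hexa-1,3-dien-1-yl]-3,4-dihydro-2H-chromene-6-carboxylate | CC1=C(CC/C(C)=C/C=C/[C@@]2(C)CCc3cc(C(=O)OC)ccc3O2)C(C)(C)CCC1 | intermediate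
24 | (2R)-2-methyl-2-[(1E,3E)-4-methyl-6-(2,6,6-trimethylcyclohex-1-en-1-yl)hexa-1,3-dien-1-yl]-3,4-dihydro-2H-chromene-6-carboxylic acid | CC1=C(CC/C(C)=C/C=C/[C@@]2(C)CCc3cc(C(=O)O)ccc3O2)C(C)(C)CCC1 | target

**Step count**

Total: 17 steps. Longest linear sequence: 13 steps (steps 1–11, 16, 17); the sulfone branch is steps 12–15.

**Steps most likely to fail**

Step 7. The conjugated lactone may be consumed by conjugate addition of pyridine or by side reactions of the titanium carbene, and the diene may be lost through acid-catalysed hydration or self-dimerisation during the titanium/aluminium work-up. The fallback sets out from Mannich base 9 and reverses the order of the two methylenations, so that the diene is unveiled by elimination in a metal-free basic medium. Tebbe methylenation of the saturated lactone carbonyl of 9 should give 1-[(6R)-6-{[(tert-butyldiphenylsilyl)oxy]methyl}-6-methyl-2-methylideneoxan-3-yl]-N,N-dimethylmethanamine F1. Quaternisation with iodomethane would give {[(6R)-6-{[(tert-butyldiphenylsilyl)oxy]methyl}-6-methyl-2-methylideneoxan-3-yl]methyl}trimethylazanium iodide F2. Hofmann elimination with KOt-Bu in THF at 0 °C, removing the allylic C3 hydrogen, should then deliver diene 12 as a filtered solution that goes straight into step 8.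

Step 8. The cycloaddition may be outpaced by dimerisation or polymerisation of the electron-rich diene at the temperature the propiolate needs, and the alkyl substituent on C4a may erode the para orientation. The fallback sets out from diene 12 and uses methyl 2-chloroacrylate, a more reactive and more strongly polarised dienophile that carries the missing unsaturation as a leaving group. Cycloaddition at or near room temperature should give methyl (2R)-2-{[(tert-butyldiphenylsilyl)oxy]methyl}-6-chloro-2-methyl-3,4,5,6,7,8-hexahydro-2H-chromene-6-carboxylate F3. Dehydrochlorination with DBU should give the conjugated dienoate methyl (2R)-2-{[(tert-butyldiphenylsilyl)oxy]methyl}-2-methyl-3,4,7,8-tetrahydro-2H-chromene-6-carboxylate F4, possibly together with its isomer 14. Either cyclohexadiene is dehydrogenated with DDQ as in step 9, and the route is rejoined at arene 15.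

Step 16. Reversible addition of the stabilised allylic sulfonyl anion may give poor E/Z control at C1'=C2', and γ-attack or geometric leakage at C3'=C4' is possible. The fallback sets out from aldehyde 17 and ketone 18 and forms the C2'–C3' bond by cross-coupling of two geometrically defined alkenyl partners.
- Boron partner: Takai–Utimoto borylolefination of 17 (CrCl2, Cl2CHBpin, LiI, THF) should give methyl (2R)-2-methyl-2-[(E)-2-(4,4,5,5-tetramethyl-1,3,2-dioxaborolan-2-yl)ethenyl]-3,4-dihydro-2H-chromene-6-carboxylate F5.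
- Iodide partner: kinetic enolisation of 18 with LDA and trapping with diethyl chlorophosphate gives diethyl 4-(2,6,6-trimethylcyclohex-1-en-1-yl)but-1-en-2-yl phosphate F6, and elimination with more LDA gives 2-(but-3-yn-1-yl)-1,3,3-trimethylcyclohex-1-ene F7. Zirconium-catalysed syn-methylalumination (Me3Al, Cp2ZrCl2 cat.) gives dimethyl[(1E)-2-methyl-4-(2,6,6-trimethylcyclohex-1-en-1-yl)but-1-en-1-yl]alumane F8, and iodinolysis gives 2-[(3E)-4-iodo-3-methylbut-3-en-1-yl]-1,3,3-trimethylcyclohex-1-ene F9.
- Coupling: Suzuki–Miyaura coupling of F5 with F9 (Pd(PPh3)4, aq K3PO4, THF) should give ester 23 with both alkene geometries retained.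

**Further compounds**

F1 | step 7 | 1-[(6R)-6-{[(tert-butyldiphenylsilyl)oxy]methyl}-6-methyl-2-methylideneoxan-3-yl]-N,N-dimethylmethanamine (C3 epimers) | CC(C)(C)[Si](c1ccccc1)(c1ccccc1)OC[C@@]1(C)CCC(CN(C)C)C(=C)O1
F2 | step 7 | {[(6R)-6-{[(tert-butyldiphenylsilyl)oxy]methyl}-6-methyl-2-methylideneoxan-3-yl]methyl}trimethylazanium iodide | CC(C)(C)[Si](c1ccccc1)(c1ccccc1)OC[C@@]1(C)CCC(C[N+](C)(C)C)C(=C)O1.[I-]
F3 | step 8 | methyl (2R)-2-{[(tert-butyldiphenylsilyl)oxy]methyl}-6-chloro-2-methyl-3,4,5,6,7,8-hexahydro-2H-chromene-6-carboxylate (C6 epimers) | CC(C)(C)[Si](c1ccccc1)(c1ccccc1)OC[C@@]1(C)CCC2=C(CCC(Cl)(C(=O)OC)C2)O1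
F4 | step 8 | methyl (2R)-2-{[(tert-butyldiphenylsilyl)oxy]methyl}-2-methyl-3,4,7,8-tetrahydro-2H-chromene-6-carboxylate | CC(C)(C)[Si](c1ccccc1)(c1ccccc1)OC[C@@]1(C)CCC2=C(CCC(C(=O)OC)=C2)O1
F5 | step 16 | methyl (2R)-2-methyl-2-[(E)-2-(4,4,5,5-tetramethyl-1,3,2-dioxaborolan-2-yl)ethenyl]-3,4-dihydro-2H-chromene-6-carboxylate | CC1(C)OB(/C=C/[C@@]2(C)CCc3cc(C(=O)OC)ccc3O2)OC1(C)C
F6 | step 16 | diethyl 4-(2,6,6-trimethylcyclohex-1-en-1-yl)but-1-en-2-yl phosphate | C=C(CCC1=C(C)CCCC1(C)C)OP(=O)(OCC)OCC
F7 | step 16 | 2-(but-3-yn-1-yl)-1,3,3-trimethylcyclohex-1-ene | C#CCCC1=C(C)CCCC1(C)C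
F8 | step 16 | dimethyl[(1E)-2-methyl-4-(2,6,6-trimethylcyclohex-1-en-1-yl)but-1-en-1-yl]alumane | C[Al](C)/C=C(\C)CCC1=C(C)CCCC1(C)C
F9 | step 16 | 2-[(3E)-4-iodo-3-methylbut-3-en-1-yl]-1,3,3-trimethylcyclohex-1-ene | I/C=C(\C)CCC1=C(C)CCCC1(C)C
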